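**Plan**

- Ring numbering: C1 (gem-diprenyl), C2 (C=O), C3 (isobutyryl-bearing), C4 (enol C–OH), C5 (carbinol, R), C6 (C=O). Two features are used: C5(OH)–C6(=O) is a tertiary α-ketol, and C3, C4 and the isobutyryl carbon can be stored as an isoxazole (ring C3 = isoxazole C4, ring C4 = isoxazole C3, isobutyryl carbon = isoxazole C5).
- Retrosynthetic cuts: the isoxazole N–O bond (giving the C4 enol and the isobutyryl C=O); C5–C6 (aldehyde-to-ketone umpolung closure); C1–C2 (acid chloride plus diprenylacetate enolate); the C5 side chain (aldehyde plus allyl, then isopropylidene by metathesis); the isoxazole itself (chloro-oxime plus β-keto ester).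
- Forward order: the isoxazole is made first and is the only ring until step 13. Its C3 ester becomes a silyl-protected prenyl carbinol, and its C4 ester becomes an acid chloride that is joined to fragment 5 (steps 1–2). Reduction, desilylation and threefold oxidation give keto aldehyde 23, the carbocycle is closed in step 13, and the isoxazole is opened and hydrolysed last.
- Stereochemistry: the only stereocentre, C5, is set in step 13 by a chiral triazolium-derived carbene (Si-face attack on the C5 ketone gives R). All carbinol centres carried before that step are racemic and are oxidised away. C5 is fully substituted afterwards and cannot epimerise.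

Key step: step 13

Assumption: one antipode of the precatalyst in step 13 gives Si-face attack; which one is to be established by a test reaction.

**Route**

Step 1
Reactants: 1 diethyl malonate; 2 prenyl bromide (1-bromo-3-methylbut-2-ene)
Product: 4 diethyl 2,2-bis(3-methylbut-2-en-1-yl)malonate, via diethyl 2-prenylmalonate 3 (not isolated)
Conditions: NaH (2.2 equiv), 2 (2.2 equiv), THF, 0 → 50 °C
Reagents that add atoms: none
Why: Malonic ester synthesis: the malonate enolate displaces bromide at the primary allylic carbon twice (SN2), so both prenyl groups arrive linear on the carbon that becomes C1.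

Step 2
Reactants: 4 diethyl 2,2-bis(3-methylbut-2-en-1-yl)malonate
Product: 5 ethyl 5-methyl-2-(3-methylbut-2-en-1-yl)hex-4-enoate
Conditions: LiCl, H2O, DMSO, 160 °C
Reagents that add atoms: none
Why: Krapcho dealkoxycarbonylation removes one ester of the quaternary malonate under neutral halide conditions that leave the trisubstituted alkenes untouched.

Step 3
Reactants: 6 ethyl 2-chloro-2-(hydroxyimino)acetate; 7 methyl 4-methyl-3-oxopentanoate
Product: 9 3-ethyl 4-methyl 5-(propan-2-yl)isoxazole-3,4-dicarboxylate, via ethoxycarbonylformonitrile oxide 8 (not isolated)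
Conditions: 7, NaH, THF, 0 °C; then 6 and Et3N added slowly, 0 → 23 °C
Reagents that add atoms: none
Why: Nitrile oxide/β-keto ester cyclocondensation: Et3N dehydrochlorinates 6 to nitrile oxide 8, the sodium enolate of 7 adds through carbon, the oximate oxygen closes on the ketone and loss of hydroxide aromatises, which can only place isopropyl at C5 and the methyl ester at C4 of the isoxazole.

Step 4
Reactants: 9 3-ethyl 4-methyl 5-(propan-2-yl)isoxazole-3,4-dicarboxylate
Product: 10 methyl 3-(hydroxymethyl)-5-(propan-2-yl)isoxazole-4-carboxylate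
Conditions: NaBH4, EtOH, 0 °C
Reagents that add atoms: none
Why: Chemoselective borohydride reduction: the C3 ester lies next to the ring C=N and is activated like a picolinate, whereas the C4 ester is a vinylogous carbonate shielded by the isopropyl group and should be left alone.

Step 5
Reactants: 10 methyl 3-(hydroxymethyl)-5-(propan-2-yl)isoxazole-4-carboxylate
Product: 11 methyl 3-formyl-5-(propan-2-yl)isoxazole-4-carboxylate
Conditions: Dess–Martin periodinane, NaHCO3, CH2Cl2, 0 → 23 °C
Reagents that add atoms: none
Why: Dess–Martin oxidation of the primary heteroaryl carbinol stops at the aldehyde under buffered, non-aqueous conditions.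

Step 6
Reactants: 11 methyl 3-formyl-5-(propan-2-yl)isoxazole-4-carboxylate; 12 allyl bromide
Product: 13 methyl 3-(1-hydroxybut-3-en-1-yl)-5-(propan-2-yl)isoxazole-4-carboxylate (racemic)
Conditions: zinc dust, THF/sat. aq. NH4Cl, 0 → 23 °C
Reagents that add atoms: none
Why: Barbier allylation: allylzinc bromide formed in the flask adds to the aldehyde only, and the aqueous NH4Cl protonates the zinc alkoxide before it can lactonise onto the neighbouring ester; the new carbinol centre is racemic and is oxidised away in step 12.

Step 7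
Reactants: 13 methyl 3-(1-hydroxybut-3-en-1-yl)-5-(propan-2-yl)isoxazole-4-carboxylate (racemic); 14 2-methylbut-2-ene
Product: 15 methyl 3-(1-hydroxy-4-methylpent-3-en-1-yl)-5-(propan-2-yl)isoxazole-4-carboxylate (racemic)
Conditions: RuCl2(=CHPh)(H2IMes)(PCy3) (second-generation Grubbs catalyst, 5 mol %), 2-methylbut-2-ene/CH2Cl2, 40 °C
Reagents that add atoms: none
Why: Olefin cross-metathesis with excess 2-methylbut-2-ene exchanges the terminal methylene for an isopropylidene group and so gives the linear prenyl carbinol, which a prenyl-metal reagent (attack through its substituted terminus) would not.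

Step 8
Reactants: 15 methyl 3-(1-hydroxy-4-methylpent-3-en-1-yl)-5-(propan-2-yl)isoxazole-4-carboxylate (racemic)
Product: 16 methyl 3-[1-(tert-butyldimethylsilyloxy)-4-methylpent-3-en-1-yl]-5-(propan-2-yl)isoxazole-4-carboxylate (racemic)
Conditions: TBSCl, imidazole, DMF, 23 °C
Reagents that add atoms: tert-butyldimethylsilyl chloride, CC(C)(C)[Si](C)(C)Cl
Why: Standard silylation of a secondary alcohol; the silyl ether hides the hydroxyl from the acid chloride formation, the enolate and the hydride that follow.

Step 9
Reactants: 16 methyl 3-[1-(tert-butyldimethylsilyloxy)-4-methylpent-3-en-1-yl]-5-(propan-2-yl)isoxazole-4-carboxylate (racemic)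
Product: 17 3-[1-(tert-butyldimethylsilyloxy)-4-methylpent-3-en-1-yl]-5-(propan-2-yl)isoxazole-4-carboxylic acid (racemic)
Conditions: LiOH, THF/MeOH/H2O, 50 °C; then 1 M HCl to pH 3–4, 0 °C
Reagents that add atoms: lithium hydroxide, [Li+].[OH-]
Why: Saponification of the hindered vinylogous-carbonate ester; a 3,4,5-trisubstituted isoxazole has no ring C–H for base to attack, and a secondary silyl ether tolerates aqueous hydroxide.

Step 10
Reactants: 17 3-[1-(tert-butyldimethylsilyloxy)-4-methylpent-3-en-1-yl]-5-(propan-2-yl)isoxazole-4-carboxylic acid (racemic); 5 ethyl 5-methyl-2-(3-methylbut-2-en-1-yl)hex-4-enoate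
Product: 20 ethyl 2-({3-[1-(tert-butyldimethylsilyloxy)-4-methylpent-3-en-1-yl]-5-(propan-2-yl)isoxazol-4-yl}carbonyl)-5-methyl-2-(3-methylbut-2-en-1-yl)hex-4-enoate (racemic), via acid chloride 18 (not isolated), via lithium ester enolate 19 (not isolated)
Conditions: 17, 1-chloro-N,N,2-trimethylprop-1-en-1-amine, CH2Cl2, 0 → 23 °C; separately 5, lithium diisopropylamide, THF, −78 °C; then 18 added, −78 → −40 °C
Reagents that add atoms: none
Why: Claisen-type C-acylation of a fully substituted lithium ester enolate by an acid chloride made under neutral conditions (no HCl near the silyl ether or the alkenes); the product has no α-hydrogen, so the β-keto ester should survive the base, and the quaternary carbon C1 and the C1–C2 bond are in place.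

Step 11
Reactants: 20 ethyl 2-({3-[1-(tert-butyldimethylsilyloxy)-4-methylpent-3-en-1-yl]-5-(propan-2-yl)isoxazol-4-yl}carbonyl)-5-methyl-2-(3-methylbut-2-en-1-yl)hex-4-enoate (racemic)
Product: 22 2-{hydroxy[3-(1-hydroxy-4-methylpent-3-en-1-yl)-5-(propan-2-yl)isoxazol-4-yl]methyl}-5-methyl-2-(3-methylbut-2-en-1-yl)hex-4-en-1-ol (diastereomer mixture), via diol silyl ether 21 (not isolated)
Conditions: LiAlH4, THF, 0 °C; then Bu4NF, THF, 23 °C
Reagents that add atoms: none
Why: Hydride reduction takes the ketone and the neopentyl ester to the 1,3-diol without touching the isoxazole N–O bond at 0 °C, and fluoride desilylation frees the third hydroxyl; the diastereomer mixture is used as such because every carbinol centre is oxidised in step 12.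

Step 12
Reactants: 22 2-{hydroxy[3-(1-hydroxy-4-methylpent-3-en-1-yl)-5-(propan-2-yl)isoxazol-4-yl]methyl}-5-methyl-2-(3-methylbut-2-en-1-yl)hex-4-en-1-ol (diastereomer mixture)
Product: 23 5-methyl-2-(3-methylbut-2-en-1-yl)-2-{[3-(4-methylpent-3-enoyl)-5-(propan-2-yl)isoxazol-4-yl]carbonyl}hex-4-enal (achiral)
Conditions: Dess–Martin periodinane (4.5 equiv), NaHCO3, CH2Cl2, 0 → 23 °C; used at once
Reagents that add atoms: none
Why: Threefold Dess–Martin oxidation under bicarbonate buffer should give both ketones and the aldehyde in one operation, the neutral medium keeping the β,γ-double bond out of conjugation and sparing the non-enolisable β-keto aldehyde from retro-Claisen cleavage.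

Step 13
Reactants: 23 5-methyl-2-(3-methylbut-2-en-1-yl)-2-{[3-(4-methylpent-3-enoyl)-5-(propan-2-yl)isoxazol-4-yl]carbonyl}hex-4-enal
Product: 24 (7R)-7-hydroxy-5,5,7-tris(3-methylbut-2-en-1-yl)-3-(propan-2-yl)-5,7-dihydro-2,1-benzisoxazole-4,6-dione
Conditions: cis-2-(pentafluorophenyl)-5a,10b-dihydro-4H,6H-indeno[2,1-b][1,2,4]triazolo[4,3-d][1,4]oxazin-2-ium tetrafluoroborate (15 mol %, used as whichever enantiomer delivers (7R)-24), i-Pr2NEt (15 mol %), toluene, 0 → 23 °C
Reagents that add atoms: none
Why: The carbene released from the triazolium salt adds to the non-enolisable C6 aldehyde, proton transfer gives the enaminol (an acyl-anion equivalent), this adds to the C5 ketone, and loss of the carbene leaves the C6 ketone beside the C5 tertiary alcohol. The closest known reaction is the carbene-catalysed enantioselective intramolecular crossed aldehyde–ketone benzoin cyclisation, which includes isoxazole-fused six-membered ketols; the present donor differs in being an α-quaternary aliphatic aldehyde. The six-membered carbocycle closes by 6-exo-trig attack of the enaminol carbon on the ketone carbonyl. The C5 stereocentre is set by the catalyst: the indane wall of the aminoindanol backbone shields one face of the enaminol, so that with the appropriate catalyst enantiomer the ketone should be met on its Si face (O > isoxazol-3-yl > CH2), which gives R. The step needs the aldehyde as sole donor, the C5 ketone as sole acceptor and no base-mediated side reaction: only the aldehyde can form an enaminol, attack on the C2 ketone would need a four-membered ring, the isoxazole edge holds the two acyl groups cis and activates the C5 ketone, the gem-diprenyl group at C1 speeds closure, and a sub-stoichiometric hindered amine with an electron-poor triazolium keeps the β,γ-unsaturated ketone from conjugating or aldolising.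

Step 14
Reactants: 24 (7R)-7-hydroxy-5,5,7-tris(3-methylbut-2-en-1-yl)-3-(propan-2-yl)-5,7-dihydro-2,1-benzisoxazole-4,6-dione
Product: 25 (6R)-5-amino-6-hydroxy-2,2,6-tris(3-methylbut-2-en-1-yl)-4-(2-methylpropanoyl)cyclohex-4-ene-1,3-dione
Conditions: Mo(CO)6, MeCN/H2O, 80 °C
Reagents that add atoms: none
Why: Reductive N–O cleavage of the isoxazole by zerovalent molybdenum hexacarbonyl in wet acetonitrile gives the vinylogous amide and, unlike hydrogenation or single-electron reductants, should leave the three alkenes and the α-ketol intact; C5 is not touched.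

Step 15
Reactants: 25 (6R)-5-amino-6-hydroxy-2,2,6-tris(3-methylbut-2-en-1-yl)-4-(2-methylpropanoyl)cyclohex-4-ene-1,3-dione
Product: 26 (6R)-5,6-dihydroxy-2,2,6-tris(3-methylbut-2-en-1-yl)-4-(2-methylpropanoyl)cyclohex-4-ene-1,3-dione (CNP0442339.2)
Conditions: 1 M aq. HCl, THF, 40 °C
Reagents that add atoms: water, O
Why: Acid hydrolysis of the primary vinylogous amide (water adds at C4, nitrogen leaves as ammonium) gives the enolised β-triketone; C5 carries no hydrogen and cannot epimerise.

**Compound list**

1 | diethyl malonate | CCOC(=O)CC(=O)OCC | starting material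
2 | prenyl bromide (1-bromo-3-methylbut-2-ene) | CC(C)=CCBr | starting material
3 | diethyl 2-(3-methylbut-2-en-1-yl)malonate | CCOC(=O)C(CC=C(C)C)C(=O)OCC | intermediate
4 | diethyl 2,2-bis(3-methylbut-2-en-1-yl)malonate | CCOC(=O)C(CC=C(C)C)(CC=C(C)C)C(=O)OCC | intermediate
5 | ethyl 5-methyl-2-(3-methylbut-2-en-1-yl)hex-4-enoate | CCOC(=O)C(CC=C(C)C)CC=C(C)C | intermediate
6 | ethyl 2-chloro-2-(hydroxyimino)acetate | CCOC(=O)C(Cl)=NO | starting material
7 | methyl 4-methyl-3-oxopentanoate | COC(=O)CC(=O)C(C)C | starting material
8 | ethoxycarbonylformonitrile oxide | CCOC(=O)C#[N+][O-] | intermediate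
9 | 3-ethyl 4-methyl 5-(propan-2-yl)isoxazole-3,4-dicarboxylate | CCOC(=O)c1noc(C(C)C)c1C(=O)OC | intermediate
10 | methyl 3-(hydroxymethyl)-5-(propan-2-yl)isoxazole-4-carboxylate | COC(=O)c1c(CO)noc1C(C)C | intermediate
11 | methyl 3-formyl-5-(propan-2-yl)isoxazole-4-carboxylate | COC(=O)c1c(C=O)noc1C(C)C | intermediate
12 | allyl bromide (3-bromoprop-1-ene) | C=CCBr | starting material
13 | methyl 3-(1-hydroxybut-3-en-1-yl)-5-(propan-2-yl)isoxazole-4-carboxylate, racemic | COC(=O)c1c(C(O)CC=C)noc1C(C)C | intermediate
14 | 2-methylbut-2-ene | CC=C(C)C | starting material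
15 | methyl 3-(1-hydroxy-4-methylpent-3-en-1-yl)-5-(propan-2-yl)isoxazole-4-carboxylate, racemic | COC(=O)c1c(C(O)CC=C(C)C)noc1C(C)C | intermediate
16 | methyl 3-[1-(tert-butyldimethylsilyloxy)-4-methylpent-3-en-1-yl]-5-(propan-2-yl)isoxazole-4-carboxylate, racemic | COC(=O)c1c(C(O[Si](C)(C)C(C)(C)C)CC=C(C)C)noc1C(C)C | intermediate
17 | 3-[1-(tert-butyldimethylsilyloxy)-4-methylpent-3-en-1-yl]-5-(propan-2-yl)isoxazole-4-carboxylic acid, racemic | OC(=O)c1c(C(O[Si](C)(C)C(C)(C)C)CC=C(C)C)noc1C(C)C | intermediate
18 | 3-[1-(tert-butyldimethylsilyloxy)-4-methylpent-3-en-1-yl]-5-(propan-2-yl)isoxazole-4-carbonyl chloride, racemic | O=C(Cl)c1c(C(O[Si](C)(C)C(C)(C)C)CC=C(C)C)noc1C(C)C | intermediate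
19 | lithium 1-ethoxy-5-methyl-2-(3-methylbut-2-en-1-yl)hexa-1,4-dien-1-olate (lithium enolate of 5) | [Li+].CCOC([O-])=C(CC=C(C)C)CC=C(C)C | intermediate
20 | ethyl 2-({3-[1-(tert-butyldimethylsilyloxy)-4-methylpent-3-en-1-yl]-5-(propan-2-yl)isoxazol-4-yl}carbonyl)-5-methyl-2-(3-methylbut-2-en-1-yl)hex-4-enoate, racemic | CCOC(=O)C(CC=C(C)C)(CC=C(C)C)C(=O)c1c(C(O[Si](C)(C)C(C)(C)C)CC=C(C)C)noc1C(C)C | intermediate
21 | 2-[{3-[1-(tert-butyldimethylsilyloxy)-4-methylpent-3-en-1-yl]-5-(propan-2-yl)isoxazol-4-yl}(hydroxy)methyl]-5-methyl-2-(3-methylbut-2-en-1-yl)hex-4-en-1-ol, diastereomer mixture | OCC(CC=C(C)C)(CC=C(C)C)C(O)c1c(C(O[Si](C)(C)C(C)(C)C)CC=C(C)C)noc1C(C)C | intermediate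
22 | 2-{hydroxy[3-(1-hydroxy-4-methylpent-3-en-1-yl)-5-(propan-2-yl)isoxazol-4-yl]methyl}-5-methyl-2-(3-methylbut-2-en-1-yl)hex-4-en-1-ol, diastereomer mixture | OCC(CC=C(C)C)(CC=C(C)C)C(O)c1c(C(O)CC=C(C)C)noc1C(C)C | intermediate
23 | 5-methyl-2-(3-methylbut-2-en-1-yl)-2-{[3-(4-methylpent-3-enoyl)-5-(propan-2-yl)isoxazol-4-yl]carbonyl}hex-4-enal | O=CC(CC=C(C)C)(CC=C(C)C)C(=O)c1c(C(C)C)onc1C(=O)CC=C(C)C | intermediate
24 | (7R)-7-hydroxy-5,5,7-tris(3-methylbut-2-en-1-yl)-3-(propan-2-yl)-5,7-dihydro-2,1-benzisoxazole-4,6-dione | CC(C)=CCC1(CC=C(C)C)C(=O)c2c(C(C)C)onc2[C@](O)(CC=C(C)C)C1=O | intermediate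
25 | (6R)-5-amino-6-hydroxy-2,2,6-tris(3-methylbut-2-en-1-yl)-4-(2-methylpropanoyl)cyclohex-4-ene-1,3-dione | CC(C)=CCC1(CC=C(C)C)C(=O)C(C(=O)C(C)C)=C(N)[C@](O)(CC=C(C)C)C1=O | intermediate
26 | (6R)-5,6-dihydroxy-2,2,6-tris(3-methylbut-2-en-1-yl)-4-(2-methylpropanoyl)cyclohex-4-ene-1,3-dione (CNP0442339.2) | CC(C)=CCC1(CC=C(C)C)C(=O)C(C(=O)C(C)C)=C(O)[C@](O)(CC=C(C)C)C1=O | target

**Step count and risks**

Total step count: 15. Longest linear sequence: 13 steps (steps 3–15, from 6 and 7); steps 1–2 make fragment 5, which joins at step 10.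

Steps most likely to fail:

Step 13. What may go wrong: enaminol formation at the neopentyl-type aldehyde may be slow, so that base-mediated migration of the β,γ-double bond into conjugation, or aldol closure of the ketone α-carbon onto the aldehyde, overtakes the carbene pathway; or the closure may proceed with poor facial selectivity at the C5 ketone. Fallback: stereocontrol is moved from the catalyst to a separation. Setting out from 23, the same ring closure is run with the small achiral precatalyst 2-(pentafluorophenyl)-6,7-dihydro-5H-pyrrolo[2,1-c][1,2,4]triazol-2-ium tetrafluoroborate (higher loading, i-Pr2NEt, toluene), which should reach the hindered aldehyde more easily, to give the racemic ketol rac-7-hydroxy-5,5,7-tris(3-methylbut-2-en-1-yl)-3-(propan-2-yl)-5,7-dihydro-2,1-benzisoxazole-4,6-dione F1. Preparative chromatography on a chiral stationary phase (supercritical CO2/alcohol) then separates the (7R)-enantiomer, which is 24 and re-enters the route at step 14, from the (7S)-enantiomer F2.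

Step 10. What may go wrong: O-acylation of the hindered enolate to a ketene acetal ester, or no coupling at all because both partners are congested, while the chloride slowly closes onto the silyl ether oxygen. Fallback: the quaternary carbon is built by alkylation instead of acylation. Setting out from 17 (converted into 18 as in step 10), acylation of the magnesium enolate of potassium ethyl malonate (MgCl2, Et3N, MeCN, 0 → 23 °C) with decarboxylation on acidic work-up should give the β-keto ester ethyl 3-{3-[1-(tert-butyldimethylsilyloxy)-4-methylpent-3-en-1-yl]-5-(propan-2-yl)isoxazol-4-yl}-3-oxopropanoate F3. Two successive C-prenylations with 2 (K2CO3, acetone, 50 °C), passing through the mono-prenylated β-keto ester F4, return to the route at 20.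

Step 15. What may go wrong: hydrolysis of the doubly conjugated vinylogous amide may be slow, and the acid and warmth it needs may start ring closure of a prenyl group onto the C4 enol or C5 hydroxyl oxygen, or acyloin rearrangement of the C5/C6 ketol. Fallback: nitrogen is removed as N2 instead of as ammonia. Setting out from 25, nitrosative deamination (NaNO2, aq. AcOH/THF, 0 °C) should nitrosate the primary nitrogen, since the enamine β-carbon C3 is fully substituted and closed to C-nitrosation. Water then displaces the diazonium-type group by addition–elimination at C4 and gives 26 directly at 0 °C; no compound beyond the list is made (F0).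

**Further compounds**

F1 | step 13 | rac-7-hydroxy-5,5,7-tris(3-methylbut-2-en-1-yl)-3-(propan-2-yl)-5,7-dihydro-2,1-benzisoxazole-4,6-dione | CC(C)=CCC1(CC=C(C)C)C(=O)c2c(C(C)C)onc2C(O)(CC=C(C)C)C1=O
F2 | step 13 | (7S)-7-hydroxy-5,5,7-tris(3-methylbut-2-en-1-yl)-3-(propan-2-yl)-5,7-dihydro-2,1-benzisoxazole-4,6-dione | CC(C)=CCC1(CC=C(C)C)C(=O)c2c(C(C)C)onc2[C@@](O)(CC=C(C)C)C1=O
F3 | step 10 | ethyl 3-{3-[1-(tert-butyldimethylsilyloxy)-4-methylpent-3-en-1-yl]-5-(propan-2-yl)isoxazol-4-yl}-3-oxopropanoate, racemic | CCOC(=O)CC(=O)c1c(C(O[Si](C)(C)C(C)(C)C)CC=C(C)C)noc1C(C)C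
F4 | step 10 | ethyl 2-({3-[1-(tert-butyldimethylsilyloxy)-4-methylpent-3-en-1-yl]-5-(propan-2-yl)isoxazol-4-yl}carbonyl)-5-methylhex-4-enoate, diastereomer mixture | CCOC(=O)C(CC=C(C)C)C(=O)c1c(C(O[Si](C)(C)C(C)(C)C)CC=C(C)C)noc1C(C)C
F0 | step 15 | none | none
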